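**Target:** (5R,7R,10R)-labda-8,13E-diene-7,15-diyl diacetate, an ent-labdane with a trans ring fusion. The 7-OAc is pseudo-equatorial, cis to the C10 methyl and trans to H5. Labdane numbering is used throughout.

**Retrosynthetic overview**
1. Target 7 ⇐ (7R)-allylic alcohol 6 by acetylation; 6 ⇐ enone 5 by axial hydride delivery, which sets C7.
2. Enone 5 ⇐ ent-labda-8,13E-dien-15-yl acetate 4 by allylic C–H oxidation at C7, the late oxygenation of the finished hydrocarbon skeleton.
3. Diene 4 ⇐ all-E geranylgeranyl acetate 2 in one catalytic, enantioselective, proton-initiated cascade: C4–C5 closes ring A, then C10–C9 closes ring B, and proton loss gives the 8(9)-alkene. This sets C5 and C10.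
4. Acetate 2 ⇐ geranylgeraniol 1; the acetate is a target substituent and also deactivates the 13-alkene so the cascade stops at the bicycle.

**Assumption:** commercial all-E geranylgeraniol (annatto-derived) is the starting material, and in step 2 whichever antipode of the acid catalyst gives the (5R,10R) series is taken, with the sense checked on the first run.

**Step 1**
Reactants: 1 (2E,6E,10E)-geranylgeraniol
Product: 2 (2E,6E,10E)-geranylgeranyl acetate
Conditions: Ac2O, pyridine, DMAP (cat.), CH2Cl2, 0 °C to rt
Reagents that add atoms: acetic anhydride, CC(=O)OC(C)=O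
Why: DMAP-catalysed O-acylation of a primary allylic alcohol; no stereocentre is involved and the acetate stays to the end.

**Step 2**
Reactants: 2 (2E,6E,10E)-geranylgeranyl acetate
Product: 4 (5R,10R)-labda-8,13E-dien-15-yl acetate, via labd-13-en-8-yl cation 3 (not isolated)
Conditions: IDPi acid (5 mol %, using the enantiomer that gives 5R,10R), (CF3)3COH/CH2Cl2 4:1, −30 °C, 72 h
Reagents that add atoms: none
Why: Proposed new method: a confined, strongly acidic chiral imidodiphosphorimidate (IDPi: two 3,3′-bis(perfluoroaryl)-BINOL phosphorus units, N-triflyl groups) protonates C3 of the terminal, most nucleophilic alkene on one face while the chain is folded chair–chair in the pocket, so C4–C5 and C10–C9 close by anti addition across the two E-alkenes (Stork–Eschenmoser) to the trans-fused cation 3, fixing C5 and C10 under catalyst control; the 13-alkene, deactivated by the solvent-hydrogen-bonded allylic acetate, does not add, and reversible proton loss drains 3 to the most substituted 8(9)-alkene; the closest known reactions are the IDPi-catalysed asymmetric cyclization of homofarnesol to ambrox in fluorinated alcohols, IDPi-catalysed protonation–rearrangement–deprotonation of simple alkenes, and BINOL·SnCl4-induced polyprenoid cyclizations.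

**Step 3**
Reactants: 4 (5R,10R)-labda-8,13E-dien-15-yl acetate
Product: 5 (5R,10R)-7-oxolabda-8,13E-dien-15-yl acetate
Conditions: CrO3, 3,5-dimethylpyrazole, CH2Cl2, −20 °C
Reagents that add atoms: chromium trioxide, O=[Cr](=O)=O
Why: Allylic oxidation (Salmond conditions) of the only ring methylene next to the electron-rich tetrasubstituted alkene, as in the C7 oxidation of 8-ene drimanes; C11 is shielded by the quaternary C10, the 13-alkene is deactivated by its acetate, and no stereocentre is touched.

**Step 4**
Reactants: 5 (5R,10R)-7-oxolabda-8,13E-dien-15-yl acetate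
Product: 6 (5R,7R,10R)-7-hydroxylabda-8,13E-dien-15-yl acetate
Conditions: NaBH4, CeCl3·7H2O, MeOH, −78 to −40 °C
Reagents that add atoms: none
Why: Luche 1,2-reduction; hydride adds axially to C7 from the face of H5, away from the axial C10 methyl, giving the pseudo-equatorial (7R) alcohol cis to that methyl, while the low temperature spares the primary acetate.

**Step 5**
Reactants: 6 (5R,7R,10R)-7-hydroxylabda-8,13E-dien-15-yl acetate
Product: 7 (5R,7R,10R)-labda-8,13E-diene-7,15-diyl diacetate
Conditions: Ac2O, pyridine, DMAP (cat.), CH2Cl2, rt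
Reagents that add atoms: acetic anhydride, CC(=O)OC(C)=O
Why: DMAP-catalysed acylation of the secondary allylic alcohol with retention at C7; any C15 acetate lost in step 4 is restored in the same operation.

**Compound list**
1 | (2E,6E,10E)-geranylgeraniol | OC/C=C(\C)CC/C=C(\C)CC/C=C(\C)CCC=C(C)C | starting material
2 | (2E,6E,10E)-geranylgeranyl acetate | CC(=O)OC/C=C(\C)CC/C=C(\C)CC/C=C(\C)CCC=C(C)C | intermediate
3 | trans-fused ent-labd-13E-en-15-yl acetate C8 carbocation (H9 trans to the C10 methyl, side chain equatorial) | CC(=O)OC/C=C(\C)CC[C@@H]1[C+](C)CC[C@@H]2C(C)(C)CCC[C@@]12C | intermediate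
4 | (5R,10R)-labda-8,13E-dien-15-yl acetate (ent-labdane, trans-decalin) | CC(=O)OC/C=C(\C)CCC1=C(C)CC[C@@H]2C(C)(C)CCC[C@@]12C | intermediate
5 | (5R,10R)-7-oxolabda-8,13E-dien-15-yl acetate | CC(=O)OC/C=C(\C)CCC1=C(C)C(=O)C[C@@H]2C(C)(C)CCC[C@@]12C | intermediate
6 | (5R,7R,10R)-7-hydroxylabda-8,13E-dien-15-yl acetate (OH cis to the C10 methyl) | CC(=O)OC/C=C(\C)CCC1=C(C)[C@H](O)C[C@@H]2C(C)(C)CCC[C@@]12C | intermediate
7 | (5R,7R,10R)-labda-8,13E-diene-7,15-diyl diacetate | CC(=O)OC/C=C(\C)CCC1=C(C)[C@H](OC(C)=O)C[C@@H]2C(C)(C)CCC[C@@]12C | target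

**Total step count:** 5. **Longest linear sequence:** 5.

**Steps most likely to fail**

Step 2 (asymmetric bicyclization). The risks are low enantioselectivity, a mixture of alkene isomers, over-cyclization to a tricycle, or ionization of the allylic acetate. The fallback sets out from 2 and gives up catalyst control in favour of a late resolution. Compound 2 is cyclized racemically with ClSO3H in 2-nitropropane at −78 °C to rac-labda-8,13E-dien-15-yl acetate F1. This is oxidized with CrO3/3,5-dimethylpyrazole to rac-7-oxolabda-8,13E-dien-15-yl acetate F2 and reduced with NaBH4/CeCl3·7H2O to rac-7-hydroxylabda-8,13E-dien-15-yl acetate F3, with the same relative configuration as 6. Candida antarctica lipase B with vinyl acetate in hexane at 35 °C then acetylates only the (7R) enantiomer, the fast-reacting one by Kazlauskas' rule. The unreacted (5S,7S,10S) alcohol is removed by chromatography, and the fallback comes back to the route at 7. If step 2 only falls short in ee, the same lipase acetylation of 6 in place of step 5 polishes the material.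

Step 3 (allylic oxidation). The risks are competing oxidation at C11 or in the side chain and over-oxidation. The fallback sets out from 4 and replaces hydrogen abstraction by an ene reaction and an oxidative transposition. Photo-oxygenation (O2, tetraphenylporphyrin, visible light, CH2Cl2, −20 °C) attacks only the tetrasubstituted alkene; oxygen enters at C9 anti to the C10 methyl with loss of the axial H7. This gives (5R,9S,10R)-9-hydroperoxylabda-7,13E-dien-15-yl acetate F4. PPh3 reduces it to (5R,9S,10R)-9-hydroxylabda-7,13E-dien-15-yl acetate F5. Pyridinium chlorochromate, [C5H5NH][CrO3Cl], in CH2Cl2 then effects the Babler–Dauben oxidative 1,3-transposition of this tertiary allylic alcohol, and the fallback comes back to the route at 5.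

Step 4 (C7 stereochemistry). The risk is that hydride delivery is poorly selective or favours the 7-epimer. The fallback sets out from 5 and rests the stereochemistry on SN2 inversion instead of facial selectivity. Whatever reduction of 5 gives the epimer, (5R,7S,10R)-7-hydroxylabda-8,13E-dien-15-yl acetate F6 is taken on rather than discarded. Mitsunobu esterification with acetic acid (PPh3, DIAD, toluene, 0 °C) inverts C7 and installs the acetate in one operation, so the fallback comes back to the route at 7 and both epimers converge on the target.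

**Further compounds**
F1 | step 2 | rac-labda-8,13E-dien-15-yl acetate (trans-decalin, both enantiomers) | CC(=O)OC/C=C(\C)CCC1=C(C)CC[C@@H]2C(C)(C)CCC[C@@]12C.CC(=O)OC/C=C(\C)CCC1=C(C)CC[C@H]2C(C)(C)CCC[C@]12C
F2 | step 2 | rac-7-oxolabda-8,13E-dien-15-yl acetate (both enantiomers) | CC(=O)OC/C=C(\C)CCC1=C(C)C(=O)C[C@@H]2C(C)(C)CCC[C@@]12C.CC(=O)OC/C=C(\C)CCC1=C(C)C(=O)C[C@H]2C(C)(C)CCC[C@]12C
F3 | step 2 | rac-7-hydroxylabda-8,13E-dien-15-yl acetate (OH cis to the C10 methyl, both enantiomers) | CC(=O)OC/C=C(\C)CCC1=C(C)[C@H](O)C[C@@H]2C(C)(C)CCC[C@@]12C.CC(=O)OC/C=C(\C)CCC1=C(C)[C@@H](O)C[C@H]2C(C)(C)CCC[C@]12C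
F4 | step 3 | (5R,9S,10R)-9-hydroperoxylabda-7,13E-dien-15-yl acetate (OOH anti to the C10 methyl) | CC(=O)OC/C=C(\C)CC[C@]1(OO)C(C)=CC[C@@H]2C(C)(C)CCC[C@@]12C
F5 | step 3 | (5R,9S,10R)-9-hydroxylabda-7,13E-dien-15-yl acetate | CC(=O)OC/C=C(\C)CC[C@]1(O)C(C)=CC[C@@H]2C(C)(C)CCC[C@@]12C
F6 | step 4 | (5R,7S,10R)-7-hydroxylabda-8,13E-dien-15-yl acetate (7-epimer of 6) | CC(=O)OC/C=C(\C)CCC1=C(C)[C@@H](O)C[C@@H]2C(C)(C)CCC[C@@]12C
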